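**Retrosynthetic overview**
1. Depside ester C–O bond (made last): target 13 ⇒ haematommic acid 12 + phenol 4.
2. Ar–CHO bond of 12 (key C–C bond): ring C-3 of methyl orsellinate 5 and C-2 of 1,3-dithiane 6 (a masked formyl anion) are joined by a [2,3]-shift of an aryloxysulfonium ylide. The O–S⁺ group turns the normally nucleophilic ortho carbon into the acceptor, so two carbons that are both natural donors are coupled.
3. Phenol 4 ⇐ methyl β-orcinolcarboxylate 1 by 4-O-benzylation, 2-O-methylation and hydrogenolysis.
4. No ring is formed: both benzene rings are bought (1 and 5).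

Assumption: the target is achiral (no stereocentre, no stable atropisomer), so no stereocontrol is needed; 1, 5 and 6 are taken as cheap commercial materials.

**Step 1**
Reactants: 1 methyl 2,4-dihydroxy-3,6-dimethylbenzoate (methyl β-orcinolcarboxylate, atraric acid)
Product: 3 methyl 4-(benzyloxy)-2-methoxy-3,6-dimethylbenzoate, via monobenzyl ether 2 (not isolated)
Conditions: K2CO3 (3 equiv), BnBr (1.05 equiv), DMF, rt; then MeI (4 equiv), 45 °C, closed flask
Reagents that add atoms: benzyl bromide BrCc1ccccc1; iodomethane CI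
Why: Two Williamson etherifications in one pot; the free, more acidic 4-OH is benzylated at rt, and the ester-chelated 2-OH reacts only afterwards with excess MeI on warming.

**Step 2**
Reactants: 3 methyl 4-(benzyloxy)-2-methoxy-3,6-dimethylbenzoate
Product: 4 methyl 4-hydroxy-2-methoxy-3,6-dimethylbenzoate
Conditions: H2 (1 atm), 10% Pd/C, EtOAc, rt
Reagents that add atoms: none
Why: Catalytic hydrogenolysis of the benzyl aryl ether; the methyl ether and methyl ester are inert.

**Step 3 (key step)**
Reactants: 5 methyl orsellinate (methyl 2,4-dihydroxy-6-methylbenzoate); 6 1,3-dithiane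
Product: 10 methyl 3-(1,3-dithian-2-yl)-2,4-dihydroxy-6-methylbenzoate, via succinimidosulfonium salt 7 (not isolated), via aryloxysulfonium salt 8 (not isolated), via cyclohexadienone 9 (not isolated)
Conditions: NCS (1.1 equiv), 6 (1.1 equiv), CH2Cl2, −70 °C; then 5 in CH2Cl2–THF, −70 °C; then Et3N (2 equiv), −70 °C → rt
Reagents that add atoms: none
Why: Gassman ortho-formylation, a [2,3]-sigmatropic (Sommelet–Hauser-type) shift of an aryloxysulfonium ylide: the free 4-OH of 5 attacks sulfur of 7, Et3N forms the ylide at dithiane C-2, and this carbanion bonds to the ortho carbon made electrophilic by the O–S⁺ leaving group; C-3 should be preferred over C-5 because the chelated salicylate fixes the C3=C4 double bond (the bias that sends Claisen rearrangements of 4-allyloxy-2-hydroxyaryl carbonyl compounds to C-3) and because the 6-methyl shields C-5; dienone 9 is racemic and its only stereocentre is lost on tautomerisation to 10.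

**Step 4**
Reactants: 10 methyl 3-(1,3-dithian-2-yl)-2,4-dihydroxy-6-methylbenzoate
Product: 11 methyl haematommate (methyl 3-formyl-2,4-dihydroxy-6-methylbenzoate)
Conditions: HgO (2 equiv), BF3·OEt2 (2 equiv), THF–H2O 85:15, rt
Reagents that add atoms: water O
Why: Hg(II)-assisted hydrolysis of the dithioacetal (Corey–Seebach unmasking); the thiophile is inert to the phenols and the ester, and the aldehyde is held by two hydrogen bonds.

**Step 5**
Reactants: 11 methyl haematommate
Product: 12 haematommic acid (3-formyl-2,4-dihydroxy-6-methylbenzoic acid)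
Conditions: conc. H2SO4, 0 °C → rt, 1 h; pour onto ice
Reagents that add atoms: water O
Why: AAC1 ester hydrolysis: the di-ortho-substituted, electron-rich benzoate ionises to an acylium ion that water captures on quenching, while the low temperature and the protonated formyl group suppress decarboxylation and sulfonation.

**Step 6**
Reactants: 12 haematommic acid; 4 methyl 4-hydroxy-2-methoxy-3,6-dimethylbenzoate
Product: 13 2'-O-methylatranorin
Conditions: TFAA (4 equiv), toluene, rt, 3 h; then aq. NaHCO3 work-up
Reagents that add atoms: none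
Why: Esterification through the mixed trifluoroacetic anhydride (classical depside coupling); both phenols of 12 are chelated to CHO/CO2H and are poor nucleophiles, so only the phenol of 4 is acylated and no protecting group is needed.

**Compound list**
1 | methyl 2,4-dihydroxy-3,6-dimethylbenzoate (methyl β-orcinolcarboxylate, atraric acid) | COC(=O)c1c(C)cc(O)c(C)c1O | starting material
2 | methyl 4-(benzyloxy)-2-hydroxy-3,6-dimethylbenzoate | COC(=O)c1c(C)cc(OCc2ccccc2)c(C)c1O | intermediate
3 | methyl 4-(benzyloxy)-2-methoxy-3,6-dimethylbenzoate | COC(=O)c1c(C)cc(OCc2ccccc2)c(C)c1OC | intermediate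
4 | methyl 4-hydroxy-2-methoxy-3,6-dimethylbenzoate | COC(=O)c1c(C)cc(O)c(C)c1OC | intermediate
5 | methyl orsellinate (methyl 2,4-dihydroxy-6-methylbenzoate) | COC(=O)c1c(C)cc(O)cc1O | starting material
6 | 1,3-dithiane | C1CSCSC1 | starting material
7 | 1-(2,5-dioxopyrrolidin-1-yl)-1,3-dithian-1-ium chloride | O=C1CCC(=O)N1[S+]1CCCSC1.[Cl-] | intermediate
8 | 1-[3-hydroxy-4-(methoxycarbonyl)-5-methylphenoxy]-1,3-dithian-1-ium chloride | COC(=O)c1c(C)cc(O[S+]2CCCSC2)cc1O.[Cl-] | intermediate
9 | methyl 3-(1,3-dithian-2-yl)-2-hydroxy-6-methyl-4-oxocyclohexa-1,5-diene-1-carboxylate (racemic) | COC(=O)C1=C(O)C(C2SCCCS2)C(=O)C=C1C | intermediate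
10 | methyl 3-(1,3-dithian-2-yl)-2,4-dihydroxy-6-methylbenzoate | COC(=O)c1c(C)cc(O)c(C2SCCCS2)c1O | intermediate
11 | methyl haematommate (methyl 3-formyl-2,4-dihydroxy-6-methylbenzoate) | COC(=O)c1c(C)cc(O)c(C=O)c1O | intermediate
12 | haematommic acid (3-formyl-2,4-dihydroxy-6-methylbenzoic acid) | OC(=O)c1c(C)cc(O)c(C=O)c1O | intermediate
13 | 2'-O-methylatranorin | COC(=O)c1c(C)cc(OC(=O)c2c(C)cc(O)c(C=O)c2O)c(C)c1OC | target

**Step count and risk**
Total steps: 6. Longest linear sequence: 4 (5 → 10 → 11 → 12 → 13); the two-step branch 1 → 3 → 4 joins in step 6.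

The three steps most likely to fail:

Step 3 (the sigmatropic shift may go partly to C-5, or the para-ester phenol may capture the sulfonium salt poorly). The fallback moves the tether to the other oxygen and sets out from 5. The free 4-OH is benzylated (BnBr, K2CO3, acetone, reflux) to give methyl 4-(benzyloxy)-2-hydroxy-6-methylbenzoate F1. Its only phenol, the chelated 2-OH, has a single open ortho carbon, C-3. The same dithiane/NCS/Et3N sequence (salt 7) is then run through this oxygen to give methyl 4-(benzyloxy)-3-(1,3-dithian-2-yl)-2-hydroxy-6-methylbenzoate F2. The benzyl ether is cleaved with BCl3 and pentamethylbenzene in CH2Cl2 at −78 °C (hydrogenolysis is avoided because of the sulfur), and the route is rejoined at 10.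

Step 5 (decarboxylation to atranol or sulfonation in sulfuric acid). The fallback changes the order and the mechanism and sets out from 10. While the aldehyde is still masked, the ester is saponified with KOH in aqueous DMSO at 90 °C to give 3-(1,3-dithian-2-yl)-2,4-dihydroxy-6-methylbenzoic acid F3. The dithiane is then removed with HgO/BF3·OEt2 in aqueous THF, and the route is rejoined at 12, with 11 skipped.

Step 6 (low yield from trifluoroacetylation or from poor solubility of the formyl acid). The fallback makes the ester bond before the formyl group and sets out from 5.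
- Exhaustive benzylation (BnBr 2.5 equiv, K2CO3, DMF, 70 °C) gives methyl 2,4-bis(benzyloxy)-6-methylbenzoate F4.
- Saponification (KOH, aqueous DMSO, 90 °C) gives 2,4-bis(benzyloxy)-6-methylbenzoic acid F5.
- Steglich coupling with 4 (DCC, DMAP, CH2Cl2) gives methyl 4-{[2,4-bis(benzyloxy)-6-methylbenzoyl]oxy}-2-methoxy-3,6-dimethylbenzoate F6.
- Hydrogenolysis (H2, Pd/C, EtOAc) gives methyl 4-[(2,4-dihydroxy-6-methylbenzoyl)oxy]-2-methoxy-3,6-dimethylbenzoate F7.
- The dithiane/NCS/Et3N sequence with 6 (through salt 7), now on the whole depside, gives methyl 4-{[3-(1,3-dithian-2-yl)-2,4-dihydroxy-6-methylbenzoyl]oxy}-2-methoxy-3,6-dimethylbenzoate F8.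
- HgO/BF3·OEt2 hydrolysis then rejoins the route at 13.

**Further compounds**
F1 | step 3 | methyl 4-(benzyloxy)-2-hydroxy-6-methylbenzoate | COC(=O)c1c(C)cc(OCc2ccccc2)cc1O
F2 | step 3 | methyl 4-(benzyloxy)-3-(1,3-dithian-2-yl)-2-hydroxy-6-methylbenzoate | COC(=O)c1c(C)cc(OCc2ccccc2)c(C2SCCCS2)c1O
F3 | step 5 | 3-(1,3-dithian-2-yl)-2,4-dihydroxy-6-methylbenzoic acid | OC(=O)c1c(C)cc(O)c(C2SCCCS2)c1O
F4 | step 6 | methyl 2,4-bis(benzyloxy)-6-methylbenzoate | COC(=O)c1c(C)cc(OCc2ccccc2)cc1OCc3ccccc3
F5 | step 6 | 2,4-bis(benzyloxy)-6-methylbenzoic acid | OC(=O)c1c(C)cc(OCc2ccccc2)cc1OCc3ccccc3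
F6 | step 6 | methyl 4-{[2,4-bis(benzyloxy)-6-methylbenzoyl]oxy}-2-methoxy-3,6-dimethylbenzoate | COC(=O)c1c(C)cc(OC(=O)c2c(C)cc(OCc3ccccc3)cc2OCc4ccccc4)c(C)c1OC
F7 | step 6 | methyl 4-[(2,4-dihydroxy-6-methylbenzoyl)oxy]-2-methoxy-3,6-dimethylbenzoate | COC(=O)c1c(C)cc(OC(=O)c2c(C)cc(O)cc2O)c(C)c1OC
F8 | step 6 | methyl 4-{[3-(1,3-dithian-2-yl)-2,4-dihydroxy-6-methylbenzoyl]oxy}-2-methoxy-3,6-dimethylbenzoate | COC(=O)c1c(C)cc(OC(=O)c2c(C)cc(O)c(C3SCCCS3)c2O)c(C)c1OC
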